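**Plan**

- Retrosynthesis: the C1'–OH goes back to a C1' ketone, which serves as the activating group for C3. The thiolactone ring bond C3–C3a is cut next, with the hydroquinone ring raised to its quinone oxidation level. Then S–C3 (thiocarboxylate plus 1-bromoheptan-2-one), C1–S (acid to thioacid) and the prenyl–C6 bond (Claisen) are cut.
- Forward: methyl 5-methoxysalicylate supplies the benzene ring. Prenyl is placed ortho to the phenol by O-alkylation, semihydrogenation and Claisen rearrangement, the C7 chain is joined at sulfur, and the five-membered thiolactone ring is closed last, at C3–C3a.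
- Enabling feature: ring C3a–C7a is a hydroquinone. As the 2-acyl-1,4-benzoquinone, C3a is β to both the C7 ring carbonyl and the C1 thioester carbonyl, and C3 is a CH2 between S2 and the C1' ketone. Its enol adds there and re-aromatisation returns the free 4,7-diol, so no protecting group is needed.
- Stereochemistry: C3, formed in the key step between ketone, sulfur and arene, is configurationally labile on purpose. C1' (R) and C3 (S) are set together in the last step by a dynamic reductive kinetic resolution with a ketoreductase.

Key step: step 6

Remark on the chemistry: 1-bromoheptan-2-one (7) is taken as a purchased compound. The ketoreductase of step 7 is an (R)-selective (anti-Prelog) enzyme, to be picked from a commercial panel for the 3S,1'R product.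

Step 1
Reactants: 1 methyl 2-hydroxy-5-methoxybenzoate; 2 3-chloro-3-methylbut-1-yne
Product: 3 methyl 5-methoxy-2-[(2-methylbut-3-yn-2-yl)oxy]benzoate
Conditions: K2CO3, KI (cat.), CuI (cat.), acetone, 56 °C
Reagents that add atoms: none
Why: Copper-assisted O-alkylation of a phenol with a tertiary propargylic chloride is the standard entry to aryl 1,1-dimethylpropargyl ethers and also works on chelated ortho-carbonyl phenols; ester and methyl ether are inert.

Step 2
Reactants: 3 methyl 5-methoxy-2-[(2-methylbut-3-yn-2-yl)oxy]benzoate
Product: 4 methyl 5-methoxy-2-[(2-methylbut-3-en-2-yl)oxy]benzoate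
Conditions: H2 (1 atm), Lindlar catalyst, quinoline, EtOAc, 23 °C
Reagents that add atoms: none
Why: Lindlar semihydrogenation of the terminal alkyne should stop at the alkene and give the 1,1-dimethylallyl aryl ether needed for the sigmatropic step.

Step 3
Reactants: 4 methyl 5-methoxy-2-[(2-methylbut-3-en-2-yl)oxy]benzoate
Product: 5 methyl 2-hydroxy-5-methoxy-3-(3-methylbut-2-en-1-yl)benzoate
Conditions: xylenes, 135 °C
Reagents that add atoms: none
Why: Aromatic Claisen rearrangement ([3,3] shift, then tautomerisation): only the ortho position C3 is free (C1 carries the ester, the para position the methoxy group), so the allyl unit should arrive there, transposed, as the prenyl group.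

Step 4
Reactants: 5 methyl 2-hydroxy-5-methoxy-3-(3-methylbut-2-en-1-yl)benzoate
Product: 6 2-hydroxy-5-methoxy-3-(3-methylbut-2-en-1-yl)benzoic acid
Conditions: LiOH·H2O, THF/MeOH/H2O, 60 °C; then 1 M HCl
Reagents that add atoms: lithium hydroxide, [Li+].[OH-]
Why: Saponification of the methyl ester (acyl substitution by hydroxide); the prenyl group and the aryl methyl ether are stable to base.

Step 5
Reactants: 6 2-hydroxy-5-methoxy-3-(3-methylbut-2-en-1-yl)benzoic acid; 7 1-bromoheptan-2-one
Product: 10 S-(2-oxoheptyl) 2-hydroxy-5-methoxy-3-(3-methylbut-2-en-1-yl)benzenecarbothioate, via acyl imidazole 8 (not isolated), via sodium thiocarboxylate 9 (not isolated)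
Conditions: CDI, THF, 23 °C; NaSH, DMF, 0 °C; then 7, 0 → 23 °C
Reagents that add atoms: sodium hydrosulfide, [Na+].[SH-]
Why: Acyl imidazole formation, thiolysis by hydrosulfide and SN2 alkylation of the soft thiocarboxylate sulfur by the α-bromo ketone are all standard, and under these nearly neutral conditions the chelated phenol should be neither acylated nor alkylated.

Step 6
Reactants: 10 S-(2-oxoheptyl) 2-hydroxy-5-methoxy-3-(3-methylbut-2-en-1-yl)benzenecarbothioate
Product: 12 rac-3-hexanoyl-4,7-dihydroxy-6-(3-methylbut-2-en-1-yl)-2-benzothiophen-1(3H)-one, via acylquinone 11 (not isolated)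
Conditions: PhI(OAc)2 (1.0 equiv), MeCN/H2O (9:1, 0.01 M), 0 °C; then NaOAc (0.3 equiv), 0 → 23 °C
Reagents that add atoms: water, O
Why: Proposed new method: PhI(OAc)2 oxidises the para-methoxyphenol to the 2-acyl-1,4-benzoquinone 11 (water adds para to the phenoxenium ion, methanol leaves); in the acetate-buffered medium the enol of the S–CH2–C(=O) unit then adds in Michael fashion to the quinone carbon next to the acylated one (the later C3a), which is β to both the C7 ring carbonyl and the thioester carbonyl, and enolisation of the ene-dione restores the aromatic 4,7-diol. The closest known reaction type is the intermolecular C-alkylation of 2-acyl- and 2-alkoxycarbonyl-1,4-benzoquinones at this same position by 1,3-dicarbonyl compounds and other enol(ate) donors with aromatisation to the hydroquinone; new here are the tether through the activating acyl group and an α-acylthio ketone as donor. The thiolactone ring closes in a 5-(enolexo) mode that is formally 5-endo-trig at the quinone C=C bond; the approach geometry is that of SNAr and Friedel–Crafts closures of benzo-fused five-membered rings and is relaxed by the two long C–S bonds and the small C–S–C angle. The new stereocentre C3 lies between the ketone, the ring sulfur and the arene, is configurationally labile and is deliberately left uncontrolled (it is fixed in step 7). The step needs C- rather than O-attack of the enol, attack at one quinone carbon only and no follow-up cyclodehydration: O-attack or attack by the other α-carbon of the ketone would give seven-membered rings, the other quinone carbons are out of reach of the tether, and the furan that usually forms from such adducts would have to be fused across the C3–C3a bond of the thiolactone, which the strain of that tricycle should prevent.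

Step 7
Reactants: 12 rac-3-hexanoyl-4,7-dihydroxy-6-(3-methylbut-2-en-1-yl)-2-benzothiophen-1(3H)-one
Product: 13 (3S)-4,7-dihydroxy-3-[(1R)-1-hydroxyhexyl]-6-(3-methylbut-2-en-1-yl)-2-benzothiophen-1(3H)-one (asperglaucin A)
Conditions: ketoreductase (anti-Prelog, L. kefir ADH family), NADP+ (cat.), i-PrOH, KPi pH 7.0/DMSO, 30 °C, N2
Reagents that add atoms: none
Why: Ketoreductase-catalysed dynamic reductive kinetic resolution: the enzyme delivers hydride (NADPH, recycled by i-PrOH) to the si face of the C1' carbonyl in the anti-Prelog sense (ring carbon C3 as large, pentyl as small substituent), which sets C1' as R, and the enzyme is chosen to accept only the 3S epimer of 12 while the other is fed in by fast enolisation of the C3–H, which sets C3 as S; thiolactone and prenyl group are not touched.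

**Compound list**

1 | methyl 2-hydroxy-5-methoxybenzoate | COC(=O)c1cc(OC)ccc1O | starting material
2 | 3-chloro-3-methylbut-1-yne | C#CC(C)(C)Cl | starting material
3 | methyl 5-methoxy-2-[(2-methylbut-3-yn-2-yl)oxy]benzoate | COC(=O)c1cc(OC)ccc1OC(C)(C)C#C | intermediate
4 | methyl 5-methoxy-2-[(2-methylbut-3-en-2-yl)oxy]benzoate | COC(=O)c1cc(OC)ccc1OC(C)(C)C=C | intermediate
5 | methyl 2-hydroxy-5-methoxy-3-(3-methylbut-2-en-1-yl)benzoate | COC(=O)c1cc(OC)cc(CC=C(C)C)c1O | intermediate
6 | 2-hydroxy-5-methoxy-3-(3-methylbut-2-en-1-yl)benzoic acid | OC(=O)c1cc(OC)cc(CC=C(C)C)c1O | intermediate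
7 | 1-bromoheptan-2-one | CCCCCC(=O)CBr | starting material
8 | [2-hydroxy-5-methoxy-3-(3-methylbut-2-en-1-yl)phenyl](1H-imidazol-1-yl)methanone (acyl imidazole) | O=C(c1cc(OC)cc(CC=C(C)C)c1O)n1ccnc1 | intermediate
9 | sodium 2-hydroxy-5-methoxy-3-(3-methylbut-2-en-1-yl)benzenecarbothioate | [Na+].[S-]C(=O)c1cc(OC)cc(CC=C(C)C)c1O | intermediate
10 | S-(2-oxoheptyl) 2-hydroxy-5-methoxy-3-(3-methylbut-2-en-1-yl)benzenecarbothioate | CCCCCC(=O)CSC(=O)c1cc(OC)cc(CC=C(C)C)c1O | intermediate
11 | S-(2-oxoheptyl) 5-(3-methylbut-2-en-1-yl)-3,6-dioxocyclohexa-1,4-diene-1-carbothioate (acylquinone) | CCCCCC(=O)CSC(=O)C1=CC(=O)C=C(CC=C(C)C)C1=O | intermediate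
12 | rac-3-hexanoyl-4,7-dihydroxy-6-(3-methylbut-2-en-1-yl)-2-benzothiophen-1(3H)-one | CCCCCC(=O)C1SC(=O)c2c(O)c(CC=C(C)C)cc(O)c21 | intermediate
13 | (3S)-4,7-dihydroxy-3-[(1R)-1-hydroxyhexyl]-6-(3-methylbut-2-en-1-yl)-2-benzothiophen-1(3H)-one (asperglaucin A) | CCCCC[C@@H](O)[C@H]1SC(=O)c2c(O)c(CC=C(C)C)cc(O)c21 | target

**Step count and risks**

Total step count: 7. Longest linear sequence: 7.

The three steps most likely to fail:

First, step 6. The acylquinone 11 may be lost to hydration or to redox exchange with the product hydroquinone before it cyclises. The thioester must also reach its less favoured rotamer for the ring to close. The product may reopen at C3–S through its ortho-quinone methide if the medium becomes basic. The fallback makes the C3–C3a bond between two molecules by known chemistry and closes the ring at sulfur. It sets out from ester 5, which PhI(OAc)2 in aqueous MeCN should oxidise to methyl 5-(3-methylbut-2-en-1-yl)-3,6-dioxocyclohexa-1,4-diene-1-carboxylate F1. Bromoketone 7 and potassium thioacetate give S-(2-oxoheptyl) ethanethioate F2. DABCO-catalysed Michael addition of F2 to F1, the documented reaction of active methylene compounds with 2-alkoxycarbonylbenzoquinones, should give methyl 2-[1-(acetylsulfanyl)-2-oxoheptyl]-3,6-dihydroxy-5-(3-methylbut-2-en-1-yl)benzoate (racemic) F3. S-Deacetylation with hydrazine acetate in DMF frees the thiol, which should close onto the neighbouring methyl ester, and the route is rejoined at 12.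

Second, step 7. The bulky ketone may be poorly accepted by the enzyme, or the enzyme may select the wrong C3 epimer and give the syn carbinol; simple polar-model (Felkin-type) hydride delivery would also favour syn, which is why an enzyme is used. The hydroquinone may oxidise in aerated buffer. The fallback sets out from 12. Corey–Bakshi–Shibata reduction ((S)-Me-CBS, catecholborane, toluene, −78 °C; ring carbon C3 as large and pentyl as small group) should set C1' as R in both C3 epimers. This gives 13 together with (3R)-4,7-dihydroxy-3-[(1R)-1-hydroxyhexyl]-6-(3-methylbut-2-en-1-yl)-2-benzothiophen-1(3H)-one F4. Brief exposure of the mixture to i-Pr2NEt in MeCN should then equilibrate C3 by reversible retro-thia-Michael opening to the ortho-quinone methide (free C4 phenol) and re-closure. This should favour the 3S,1'R isomer, the only one in which the carbinol H lies over the bicycle while the pentyl group points away and the OH stays anti to sulfur and hydrogen-bonded to the C4 hydroxyl. The route is rejoined at 13.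

Third, step 1. O-Alkylation of the chelated, hindered phenoxide may be slow, with elimination of the tertiary chloride to the enyne competing. The fallback sets out from 1. Bromination ortho to the hydroxyl group (Br2, CH2Cl2, 0 °C) should give methyl 3-bromo-2-hydroxy-5-methoxybenzoate F5. Stille coupling of F5 with tributyl(3-methylbut-2-en-1-yl)stannane (Pd(PPh3)4, DMF, 90 °C) joins the prenyl group directly and rejoins the route at 5, bypassing 3 and 4.

Further compounds
F1 | step 6 | methyl 5-(3-methylbut-2-en-1-yl)-3,6-dioxocyclohexa-1,4-diene-1-carboxylate | COC(=O)C1=CC(=O)C=C(CC=C(C)C)C1=O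
F2 | step 6 | S-(2-oxoheptyl) ethanethioate | CCCCCC(=O)CSC(C)=O
F3 | step 6 | methyl 2-[1-(acetylsulfanyl)-2-oxoheptyl]-3,6-dihydroxy-5-(3-methylbut-2-en-1-yl)benzoate (racemic) | CCCCCC(=O)C(SC(C)=O)c1c(O)cc(CC=C(C)C)c(O)c1C(=O)OC
F4 | step 7 | (3R)-4,7-dihydroxy-3-[(1R)-1-hydroxyhexyl]-6-(3-methylbut-2-en-1-yl)-2-benzothiophen-1(3H)-one | CCCCC[C@@H](O)[C@@H]1SC(=O)c2c(O)c(CC=C(C)C)cc(O)c21
F5 | step 1 | methyl 3-bromo-2-hydroxy-5-methoxybenzoate | COC(=O)c1cc(OC)cc(Br)c1O
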